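## Retrosynthetic overview

- Menaquinone-8 is disconnected by a one-pot Dötz benzannulation and oxidation into pentacarbonyl[methoxy(phenyl)methylidene]chromium, one of its CO ligands, and a 2-alkyne carrying the all-E octaprenyl chain. Ring B (the quinone ring) is the only ring formed and is built onto the purchased benzene ring A. Three C–C bonds form: carbene C to alkyne C, alkyne C to CO, and CO to an ortho carbon of the phenyl group.
- Enabling feature: ring B carries oxygen on C1 and C4, both carbon substituents on the C2=C3 bond, and is fused at C4a–C8a to an unsubstituted benzene ring. C2=C3 therefore maps onto an alkyne, C1 (next to the methyl-bearing C2) onto a carbene carbon already bonded to phenyl, and C4 onto CO. Because C1 and C4 both end as C=O, either orientation of the alkyne gives the same quinone.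
- The enyne comes from all-E-octaprenyl bromide and 1-propynylmagnesium bromide by copper-catalysed allylic substitution.
- The octaprenyl chain comes from a Biellmann coupling of two C20 halves, both made from all-E-geranylgeraniol (an allylic sulfone and an ω-bromide from terminal allylic oxidation), followed by palladium-catalysed hydride desulfonylation.
- The carbene complex comes from Cr(CO)6 and phenyllithium, then O-methylation.

Key step: step 12

Assumption: the naphthol complex of the key step is drawn as the expected major regioisomer (chain-bearing carbon next to the hydroxyl-bearing carbon); the other regioisomer is oxidised to the same quinone and is not numbered. all-E-Geranylgeraniol, 1-propynylmagnesium bromide (THF solution), Cr(CO)6 and phenyllithium are taken as purchased.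

## Route

Step 1
Reactants: 1 all-E-geranylgeraniol
Product: 2 all-E-geranylgeranyl bromide
Conditions: PBr3 (0.4 equiv), Et2O, −10 to 0 °C
Reagents that add atoms: phosphorus tribromide, BrP(Br)Br
Why: Bromination of a primary allylic alcohol through its phosphite ester at low temperature is the standard entry to polyprenyl bromides and should leave the allylic position untransposed and the E alkenes unchanged.

Step 2
Reactants: 2 all-E-geranylgeranyl bromide
Product: 3 all-E-geranylgeranyl phenyl sulfone
Conditions: PhSO2Na, DMF, rt
Reagents that add atoms: sodium benzenesulfinate, [Na+].[O-]S(=O)c1ccccc1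
Why: S-Alkylation of the sulfinate by a primary allylic bromide (SN2) in a dipolar aprotic solvent should give the allylic sulfone without allylic transposition.

Step 3
Reactants: 1 all-E-geranylgeraniol
Product: 4 all-E-geranylgeranyl tert-butyldiphenylsilyl ether
Conditions: TBDPSCl, imidazole, CH2Cl2, rt
Reagents that add atoms: tert-butyl(chloro)diphenylsilane, CC(C)(C)[Si](Cl)(c1ccccc1)c1ccccc1
Why: Imidazole-promoted silylation of a primary alcohol; the TBDPS ether is chosen because it should survive the selenium oxidation, the sulfonyl carbanion and the hydride of the later steps.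

Step 4
Reactants: 4 all-E-geranylgeranyl tert-butyldiphenylsilyl ether
Product: 5 (2E,6E,10E,14E)-16-[(tert-butyldiphenylsilyl)oxy]-2,6,10,14-tetramethylhexadeca-2,6,10,14-tetraen-1-ol
Conditions: SeO2 (cat.), t-BuOOH, salicylic acid (cat.), CH2Cl2, 0 °C to rt
Reagents that add atoms: selenium dioxide (oxygen donor, catalytic), O=[Se]=O; tert-butyl hydroperoxide (terminal oxidant that regenerates it), CC(C)(C)OO
Why: Riley-type allylic oxidation (ene reaction, then [2,3]-sigmatropic shift) should go preferentially at the E-methyl group of the terminal isopropylidene unit, the most accessible trisubstituted alkene, and the cyclic [2,3] shift fixes the new 2E geometry.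

Step 5
Reactants: 5 the ω-hydroxy silyl ether
Product: 6 (2E,6E,10E,14E)-16-bromo-1-[(tert-butyldiphenylsilyl)oxy]-3,7,11,15-tetramethylhexadeca-2,6,10,14-tetraene
Conditions: CBr4, PPh3, CH2Cl2, 0 °C
Reagents that add atoms: carbon tetrabromide, BrC(Br)(Br)Br
Why: Appel bromination under neutral conditions should convert the primary allylic alcohol to the bromide without transposition and without touching the silyl ether.

Step 6
Reactants: 3 all-E-geranylgeranyl phenyl sulfone; 6 the ω-bromo silyl ether
Product: 7 all-E C40 sulfone silyl ether (17-phenylsulfonyl octaprenyl TBDPS ether, racemic at the sulfonyl-bearing carbon)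
Conditions: 3, n-BuLi, THF/DMPU, −78 °C; then 6, −78 to −40 °C
Reagents that add atoms: none
Why: Biellmann coupling, in which the α-sulfonyl allylic carbanion is alkylated at its α-carbon by the primary allylic bromide (SN2); the new stereocenter forms as a racemate and is erased in step 7.

Step 7
Reactants: 7 all-E C40 sulfone silyl ether
Product: 8 all-E-octaprenyl tert-butyldiphenylsilyl ether
Conditions: PdCl2(dppp) (5 mol %; dppp = 1,3-bis(diphenylphosphino)propane), LiBHEt3, THF, 0 °C
Reagents that add atoms: none
Why: Palladium-catalysed hydride desulfonylation of an allylic sulfone through a π-allylpalladium hydride, where the bidentate phosphine should direct hydride to the less substituted allyl terminus so the trisubstituted E alkene stays in place.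

Step 8
Reactants: 8 all-E-octaprenyl tert-butyldiphenylsilyl ether
Product: 9 all-E-octaprenol
Conditions: Bu4NF, THF, rt
Reagents that add atoms: none
Why: Fluoride-driven cleavage of the Si–O bond, a standard desilylation that does not affect the skipped polyene.

Step 9
Reactants: 9 all-E-octaprenol
Product: 10 all-E-octaprenyl bromide
Conditions: PBr3 (0.4 equiv), Et2O, −10 to 0 °C; used crude
Reagents that add atoms: phosphorus tribromide, BrP(Br)Br
Why: Same primary allylic bromination as step 1, with the sensitive bromide taken on directly to avoid allylic equilibration.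

Step 10
Reactants: 10 all-E-octaprenyl bromide; 11 1-propynylmagnesium bromide
Product: 12 (5E,9E,13E,17E,21E,25E,29E)-6,10,14,18,22,26,30,34-octamethylpentatriaconta-5,9,13,17,21,25,29,33-octaen-2-yne
Conditions: CuI (10 mol %), THF, 0 to 40 °C
Reagents that add atoms: none
Why: Copper-catalysed substitution of a primary allylic bromide by an alkynyl Grignard reagent, where the alkynylcopper species should attack the unhindered α-carbon of the prenyl-type halide to give the 1,4-enyne with the 5E alkene retained.

Step 11
Reactants: 13 hexacarbonylchromium; 14 phenyllithium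
Product: 16 pentacarbonyl[methoxy(phenyl)methylidene]chromium, via lithium pentacarbonyl(benzoyl)chromate 15 (not isolated)
Conditions: Et2O, 0 °C to rt; then Me3OBF4, CH2Cl2, 0 °C
Reagents that add atoms: trimethyloxonium tetrafluoroborate, C[O+](C)C.F[B-](F)(F)F
Why: Fischer carbene synthesis, in which the aryllithium adds to a CO ligand to give the acylmetalate and the Meerwein salt O-methylates it.

Step 12
Reactants: 12 the octaprenyl enyne; 16 pentacarbonyl[methoxy(phenyl)methylidene]chromium
Product: 18 menaquinone-8, via tricarbonylchromium naphthol complex 17 (not isolated)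
Conditions: 16 (1.3 equiv), t-BuOMe, 55 °C, Ar; then (NH4)2Ce(NO3)6, MeCN/H2O, 0 °C
Reagents that add atoms: water, O
Why: Dötz benzannulation: loss of one CO from 16 opens a site on zerovalent chromium, the alkyne of 12 inserts into the Cr=C bond (carbene carbon to the methyl-bearing alkyne carbon in the favoured orientation), a CO ligand inserts to give a chromium-bound dienylketene whose ketene carbon is bonded to the chain-bearing alkyne carbon, and 6π-electrocyclization onto an ortho carbon of the phenyl group followed by tautomerization gives complex 17 of the 4-methoxy-1-naphthol. The closest known reaction type is the benzannulation of pentacarbonyl[aryl(alkoxy)carbene]chromium complexes with internal alkynes, isoprenoid 1,4-enynes included, with oxidative work-up to 1,4-naphthoquinones. Ring B is the only ring closed, by 6π electrocyclic closure of the dienylketene (overall a [3+2+1] assembly of carbene, alkyne and CO), and no stereocenter is created. The step needs chemoselectivity for the alkyne over the eight trisubstituted alkenes, secured by the much higher reactivity of alkynes towards the unsaturated carbene and by the CH2 spacer that keeps the nearest alkene out of reach for cyclopropanation; it also needs CO insertion to outrun indene formation, which chromium, the methoxy donor and an ether solvent at about 55 °C favour. Regiochemistry of alkyne insertion is not critical, because (NH4)2Ce(NO3)6 strips the chromium and converts either regioisomeric 4-methoxy-1-naphthol into the same quinone, water attacking the methoxy-bearing carbon with loss of methanol. The all-E chain should pass unchanged, since no allylmetal or strongly acidic species able to isomerize the skipped alkenes is formed.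

## Compound list

1 | all-E-geranylgeraniol, (2E,6E,10E)-3,7,11,15-tetramethylhexadeca-2,6,10,14-tetraen-1-ol | CC(C)=CCC/C(C)=C/CC/C(C)=C/CC/C(C)=C/CO | starting material
2 | all-E-geranylgeranyl bromide | CC(C)=CCC/C(C)=C/CC/C(C)=C/CC/C(C)=C/CBr | intermediate
3 | all-E-geranylgeranyl phenyl sulfone | CC(C)=CCC/C(C)=C/CC/C(C)=C/CC/C(C)=C/CS(=O)(=O)c1ccccc1 | intermediate
4 | all-E-geranylgeranyl tert-butyldiphenylsilyl ether | CC(C)=CCC/C(C)=C/CC/C(C)=C/CC/C(C)=C/CO[Si](c1ccccc1)(c1ccccc1)C(C)(C)C | intermediate
5 | (2E,6E,10E,14E)-16-[(tert-butyldiphenylsilyl)oxy]-2,6,10,14-tetramethylhexadeca-2,6,10,14-tetraen-1-ol | OC/C(C)=C/CC/C(C)=C/CC/C(C)=C/CC/C(C)=C/CO[Si](c1ccccc1)(c1ccccc1)C(C)(C)C | intermediate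
6 | (2E,6E,10E,14E)-16-bromo-1-[(tert-butyldiphenylsilyl)oxy]-3,7,11,15-tetramethylhexadeca-2,6,10,14-tetraene | BrC/C(C)=C/CC/C(C)=C/CC/C(C)=C/CC/C(C)=C/CO[Si](c1ccccc1)(c1ccccc1)C(C)(C)C | intermediate
7 | all-E C40 sulfone silyl ether (phenylsulfonyl group on C17 of the octaprenyl chain, racemic) | CC(C)=CCC/C(C)=C/CC/C(C)=C/CC/C(C)=C/C(S(=O)(=O)c1ccccc1)C/C(C)=C/CC/C(C)=C/CC/C(C)=C/CC/C(C)=C/CO[Si](c1ccccc1)(c1ccccc1)C(C)(C)C | intermediate
8 | all-E-octaprenyl tert-butyldiphenylsilyl ether | CC(C)=CCC/C(C)=C/CC/C(C)=C/CC/C(C)=C/CC/C(C)=C/CC/C(C)=C/CC/C(C)=C/CC/C(C)=C/CO[Si](c1ccccc1)(c1ccccc1)C(C)(C)C | intermediate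
9 | all-E-octaprenol, (2E,6E,10E,14E,18E,22E,26E)-3,7,11,15,19,23,27,31-octamethyldotriaconta-2,6,10,14,18,22,26,30-octaen-1-ol | CC(C)=CCC/C(C)=C/CC/C(C)=C/CC/C(C)=C/CC/C(C)=C/CC/C(C)=C/CC/C(C)=C/CC/C(C)=C/CO | intermediate
10 | all-E-octaprenyl bromide | CC(C)=CCC/C(C)=C/CC/C(C)=C/CC/C(C)=C/CC/C(C)=C/CC/C(C)=C/CC/C(C)=C/CC/C(C)=C/CBr | intermediate
11 | 1-propynylmagnesium bromide | CC#C[Mg]Br | starting material
12 | (5E,9E,13E,17E,21E,25E,29E)-6,10,14,18,22,26,30,34-octamethylpentatriaconta-5,9,13,17,21,25,29,33-octaen-2-yne | CC(C)=CCC/C(C)=C/CC/C(C)=C/CC/C(C)=C/CC/C(C)=C/CC/C(C)=C/CC/C(C)=C/CC/C(C)=C/CC#CC | intermediate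
13 | hexacarbonylchromium, Cr(CO)6 | O=C=[Cr](=C=O)(=C=O)(=C=O)(=C=O)=C=O | starting material
14 | phenyllithium | [Li]c1ccccc1 | starting material
15 | lithium pentacarbonyl(benzoyl)chromate | [Li+].[O-]C(c1ccccc1)=[Cr](=C=O)(=C=O)(=C=O)(=C=O)=C=O | intermediate
16 | pentacarbonyl[methoxy(phenyl)methylidene]chromium | COC(c1ccccc1)=[Cr](=C=O)(=C=O)(=C=O)(=C=O)=C=O | intermediate
17 | tricarbonylchromium complex (η6 on ring B) of 4-methoxy-3-methyl-2-(all-E-octaprenyl)naphthalen-1-ol; hapticity not expressible in SMILES, so written as separate parts | CC(C)=CCC/C(C)=C/CC/C(C)=C/CC/C(C)=C/CC/C(C)=C/CC/C(C)=C/CC/C(C)=C/CC/C(C)=C/Cc1c(C)c(OC)c2ccccc2c1O.[Cr].[C-]#[O+].[C-]#[O+].[C-]#[O+] | intermediate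
18 | menaquinone-8, 2-methyl-3-(all-E-octaprenyl)naphthalene-1,4-dione | CC(C)=CCC/C(C)=C/CC/C(C)=C/CC/C(C)=C/CC/C(C)=C/CC/C(C)=C/CC/C(C)=C/CC/C(C)=C/CC1=C(C)C(=O)c2ccccc2C1=O | target

## Summary

Total step count: 12. Longest linear sequence: 9 steps (steps 3, 4, 5, 6, 7, 8, 9, 10 and 12, from 1 to 18).

Steps most likely to fail:

1. Step 4. Oxidation may spread over the internal allylic positions and run on to the enal, so that site selectivity and conversion to the terminal E-allylic alcohol are poor. Fallback, from 4 back to 5, builds the terminal E-allylic alcohol by cleavage and olefination. NBS in aqueous THF at 0 °C should give the terminal bromohydrin F1. K2CO3 in MeOH closes it to the terminal epoxide F2. Periodic acid in THF/Et2O cleaves this to the trisnor aldehyde F3. Wittig reaction with ethyl 2-(triphenylphosphoranylidene)propanoate in CH2Cl2 should give the ethyl (E)-2-methyl enoate F4. DIBAL-H in CH2Cl2 at −78 °C reduces it to 5, where the route is rejoined.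

2. Step 12. Cyclization without CO insertion (indene formation) and alkyne oligomerization may compete with the benzannulation, and the polyene chain may be degraded oxidatively during the cerium work-up. Fallback, from 10 to 18, builds ring B from a preformed naphthalene instead. Menadione F5 is reduced and methylated (Na2S2O4, then Me2SO4, KOH) to 1,4-dimethoxy-2-methylnaphthalene F6. Br2 in CH2Cl2 at 0 °C should give 2-bromo-1,4-dimethoxy-3-methylnaphthalene F7. Mg in THF gives (1,4-dimethoxy-3-methylnaphthalen-2-yl)magnesium bromide F8. With CuBr·SMe2 (cat.) this is alkylated by bromide 10 to 1,4-dimethoxy-2-methyl-3-(all-E-octaprenyl)naphthalene F9. (NH4)2Ce(NO3)6 in MeCN/H2O at 0 °C then oxidizes F9 to 18.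

3. Step 10. The alkynylcopper species may attack the tertiary γ-carbon (allylic transposition), and the 2E geometry may be partly lost through allylcopper equilibration. Fallback, from 10 to 12, is a Stille coupling of 10 with tributyl(1-propynyl)stannane (Pd(PPh3)4, THF, 50 °C). It goes through a π-allylpalladium intermediate that should couple at the less substituted terminus with retention of the E alkene, and gives 12 directly without new intermediates.

Further compounds
F1 | step 4 | (6E,10E,14E)-3-bromo-16-[(tert-butyldiphenylsilyl)oxy]-2,6,10,14-tetramethylhexadeca-6,10,14-trien-2-ol (racemic) | CC(C)(O)C(Br)CC/C(C)=C/CC/C(C)=C/CC/C(C)=C/CO[Si](c1ccccc1)(c1ccccc1)C(C)(C)C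
F2 | step 4 | terminal epoxide, 14,15-epoxide of 4 (racemic) | CC1(C)OC1CC/C(C)=C/CC/C(C)=C/CC/C(C)=C/CO[Si](c1ccccc1)(c1ccccc1)C(C)(C)C
F3 | step 4 | (4E,8E,12E)-14-[(tert-butyldiphenylsilyl)oxy]-4,8,12-trimethyltetradeca-4,8,12-trienal | O=CCC/C(C)=C/CC/C(C)=C/CC/C(C)=C/CO[Si](c1ccccc1)(c1ccccc1)C(C)(C)C
F4 | step 4 | ethyl (2E,6E,10E,14E)-16-[(tert-butyldiphenylsilyl)oxy]-2,6,10,14-tetramethylhexadeca-2,6,10,14-tetraenoate | CCOC(=O)/C(C)=C/CC/C(C)=C/CC/C(C)=C/CC/C(C)=C/CO[Si](c1ccccc1)(c1ccccc1)C(C)(C)C
F5 | step 12 | menadione (purchased) | CC1=CC(=O)c2ccccc2C1=O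
F6 | step 12 | 1,4-dimethoxy-2-methylnaphthalene | COc1cc(C)c(OC)c2ccccc12
F7 | step 12 | 2-bromo-1,4-dimethoxy-3-methylnaphthalene | COc1c(Br)c(C)c(OC)c2ccccc12
F8 | step 12 | (1,4-dimethoxy-3-methylnaphthalen-2-yl)magnesium bromide | COc1c([Mg]Br)c(C)c(OC)c2ccccc12
F9 | step 12 | 1,4-dimethoxy-2-methyl-3-(all-E-octaprenyl)naphthalene | CC(C)=CCC/C(C)=C/CC/C(C)=C/CC/C(C)=C/CC/C(C)=C/CC/C(C)=C/CC/C(C)=C/CC/C(C)=C/Cc1c(C)c(OC)c2ccccc2c1OC
F0 | step 10 | none | none
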